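**Retrosynthetic overview**
- The target is made last by one RuO4 oxidation of an 8α-acetoxy decalin that carries a 4α-phenyl group and a but-3-enyl chain at C9. The phenyl ring becomes the C18 acid and the terminal alkene becomes the C13 acid.
- That acetate comes from the tertiary alkenol, which comes from a tricyclic δ-lactone by reduction to the lactol and methylenation.
- Key disconnection: the lactone comes from an acyclic phenyl-capped triene acid in one asymmetric proton-initiated cascade. Ring A (C4–C5) forms first, then ring B (C9–C10), then lactone ring C (C8–O). The carboxyl plays the part of the water that captures the C8 cation in labdane biosynthesis.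
- The triene acid comes from a Wittig reaction on a trisnor aldehyde, made from ethyl farnesylacetate by terminal epoxidation and cleavage; that ester comes from (2E,6E)-farnesyl bromide and ethyl acetate.

Assumption: the sense of induction of the chiral acid in step 5 cannot be predicted for this new substrate, so the (S,S) antipode is written and the (R,R) antipode is used instead if a calibration run gives the mirror-image lactone. Bicyclic compounds carry labdane numbering (α = face opposite to the C10 methyl; C18 = the 4α carbon).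

**Route**

Step 1
Reactants: 1 (2E,6E)-farnesyl bromide; 2 ethyl acetate
Product: 3 ethyl (4E,8E)-5,9,13-trimethyltetradeca-4,8,12-trienoate
Conditions: LiN(iPr)2, THF, −78 °C; then 1, DMPU, −78 → −40 °C
Reagents that add atoms: none
Why: SN2 alkylation of the lithium ester enolate at the primary allylic bromide (enolate alkylation) adds the two-carbon acid terminus and leaves untouched the two E-trisubstituted alkenes whose geometry later fixes the trans ring fusion and the C8/C9 relationship.

Step 2
Reactants: 3 ethyl (4E,8E)-5,9,13-trimethyltetradeca-4,8,12-trienoate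
Product: 5 ethyl (4E,8E)-12,13-epoxy-5,9,13-trimethyltetradeca-4,8-dienoate, via bromohydrin 4 (not isolated)
Conditions: NBS, THF/H2O, 0 °C; then K2CO3, EtOH, rt
Reagents that add atoms: water, O; N-bromosuccinimide, O=C1CCC(=O)N1Br (its bromine stays in 4 only)
Why: van Tamelen terminal-selective bromohydrin formation (Markovnikov opening of the bromonium ion of the most exposed alkene by water) followed by intramolecular Williamson closure gives the racemic terminal epoxide, whose stereocentre is deleted in the next step.

Step 3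
Reactants: 5 ethyl (4E,8E)-12,13-epoxy-5,9,13-trimethyltetradeca-4,8-dienoate
Product: 6 ethyl (4E,8E)-5,9-dimethyl-12-oxododeca-4,8-dienoate
Conditions: H5IO6, THF/H2O, 0 °C → rt
Reagents that add atoms: none
Why: acid-mediated epoxide hydrolysis and periodate glycol cleavage (Malaprade oxidation) excise acetone and leave the trisnor aldehyde, whose oxygen is the former epoxide oxygen.

Step 4
Reactants: 6 ethyl (4E,8E)-5,9-dimethyl-12-oxododeca-4,8-dienoate; 7 (1-phenylethyl)triphenylphosphonium bromide
Product: 9 (4E,8E)-5,9-dimethyl-13-phenyltetradeca-4,8,12-trienoic acid, via ethyl ester 8 (not isolated)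
Conditions: 7, n-BuLi, THF, 0 °C; 6, −78 °C → rt; then LiOH, MeOH/H2O, 40 °C; HCl (1 M) to pH 4, 0 °C
Reagents that add atoms: lithium hydroxide, [Li+].[OH-]
Why: Wittig olefination with the semistabilised secondary ylide builds the trisubstituted styrene terminus (its 12E/12Z ratio is immaterial because both isomers give the same tertiary benzylic cation on protonation) and ester saponification frees the carboxyl that will terminate the cascade.

Step 5
Reactants: 9 (4E,8E)-5,9-dimethyl-13-phenyltetradeca-4,8,12-trienoic acid
Product: 10 (4R,5R,8R,9R,10S)-4-phenyl-14,15,16,18-tetranorlabdan-13,8-olide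
Conditions: (S,S)-imidodiphosphorimidate acid from two (S)-3,3'-bis[3,5-bis(trifluoromethyl)phenyl]-BINOL units with N-SO2CF3 groups (IDPi, 5 mol%), (CF3)3COH/CH2Cl2, −20 °C, 0.02 M
Reagents that add atoms: none
Why: Proposed new method: the confined chiral acid protonates the most basic alkene of 9 (the styrene, at the carbon that becomes C3) to a contact ion pair of the C4 benzylic cation, which is captured in a chair–chair fold by the C8=C9 alkene of 9 (ring A, bond C4–C5, phenyl equatorial = 4α to avoid the 1,3-diaxial clash with the future C10 methyl) and then by the C4=C5 alkene of 9 (ring B, bond C9–C10, trans-decalin), the C8 cation being trapped anti by the carboxyl (lactone ring C, 8α-O, 9β chain), so that the chiral anion sets C4, C5, C8, C9 and C10 in one event; the closest known reactions are the IDPi-catalysed asymmetric proton-initiated cyclisation of homofarnesol to ambrox-type ethers and the acid-mediated cyclisation of farnesylacetic acid to ambreinolide.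

Step 6
Reactants: 10 (4R,5R,8R,9R,10S)-4-phenyl-14,15,16,18-tetranorlabdan-13,8-olide
Product: 11 (4R,5R,8R,9R,10S)-8,13-epoxy-4-phenyl-14,15,16,18-tetranorlabdan-13-ol
Conditions: iBu2AlH (1.1 equiv), CH2Cl2, −78 °C
Reagents that add atoms: none
Why: partial hydride reduction of the lactone stops at the aluminium lactolate at low temperature (lactone-to-lactol reduction) and touches no stereocentre.

Step 7
Reactants: 11 (4R,5R,8R,9R,10S)-8,13-epoxy-4-phenyl-14,15,16,18-tetranorlabdan-13-ol
Product: 12 (4R,5R,8R,9R,10S)-4-phenyl-15,16,18-trinorlabd-13-en-8-ol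
Conditions: Ph3PCH3Br, KOtBu (3 equiv), THF, 0 → 60 °C
Reagents that add atoms: methyltriphenylphosphonium bromide, C[P+](c1ccccc1)(c1ccccc1)c1ccccc1.[Br-]
Why: the lactol equilibrates with its open 8-hydroxy aldehyde, which undergoes Wittig methylenation to a terminal alkene (the masked C13 carboxyl) and frees the tertiary 8α-hydroxyl with C8 and C9 untouched.

Step 8
Reactants: 12 (4R,5R,8R,9R,10S)-4-phenyl-15,16,18-trinorlabd-13-en-8-ol
Product: 13 (4R,5R,8R,9R,10S)-4-phenyl-15,16,18-trinorlabd-13-en-8-yl acetate
Conditions: Ac2O, Et3N, 4-(dimethylamino)pyridine, CH2Cl2, 40 °C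
Reagents that add atoms: acetic anhydride, CC(=O)OC(C)=O
Why: nucleophile-catalysed (Steglich-type) acylation acetylates the hindered tertiary alcohol with retention at C8 because only the O–H bond is broken, and no carboxyl is present yet that could relactonise.

Step 9
Reactants: 13 (4R,5R,8R,9R,10S)-4-phenyl-15,16,18-trinorlabd-13-en-8-yl acetate
Product: 14 (4R,5R,8R,9R,10S)-8-acetoxy-14,15,16-trinorlabdane-13,18-dioic acid
Conditions: RuCl3 (5 mol%), NaIO4 (20 equiv), CCl4/MeCN/H2O 2:2:3, rt
Reagents that add atoms: sodium periodate, [Na+].[O-]I(=O)(=O)=O (oxygen relayed through RuO4); water, O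
Why: catalytic RuO4 (Sharpless RuCl3/NaIO4 oxidation) cleaves the terminal alkene to the C13 acid and degrades the phenyl ring to the C18 acid with the ipso carbon retained, so the 4α-carboxyl keeps the configuration set in step 5 while the tertiary acetate and all stereocentres are inert.

**Compound list**

1 | (2E,6E)-farnesyl bromide | BrC/C=C(C)/CC/C=C(C)/CCC=C(C)C | starting material
2 | ethyl acetate | CCOC(C)=O | starting material
3 | ethyl (4E,8E)-5,9,13-trimethyltetradeca-4,8,12-trienoate | CCOC(=O)CC/C=C(C)/CC/C=C(C)/CCC=C(C)C | intermediate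
4 | ethyl (4E,8E)-12-bromo-13-hydroxy-5,9,13-trimethyltetradeca-4,8-dienoate (racemic bromohydrin) | CCOC(=O)CC/C=C(C)/CC/C=C(C)/CCC(Br)C(C)(C)O | intermediate (not isolated)
5 | ethyl (4E,8E)-12,13-epoxy-5,9,13-trimethyltetradeca-4,8-dienoate (racemic) | CCOC(=O)CC/C=C(C)/CC/C=C(C)/CCC1OC1(C)C | intermediate
6 | ethyl (4E,8E)-5,9-dimethyl-12-oxododeca-4,8-dienoate | CCOC(=O)CC/C=C(C)/CC/C=C(C)/CCC=O | intermediate
7 | (1-phenylethyl)triphenylphosphonium bromide (racemic) | CC(c1ccccc1)[P+](c1ccccc1)(c1ccccc1)c1ccccc1.[Br-] | starting material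
8 | ethyl (4E,8E)-5,9-dimethyl-13-phenyltetradeca-4,8,12-trienoate (12E/12Z mixture) | CCOC(=O)CC/C=C(C)/CC/C=C(C)/CCC=C(C)c1ccccc1 | intermediate (not isolated)
9 | (4E,8E)-5,9-dimethyl-13-phenyltetradeca-4,8,12-trienoic acid (12E/12Z mixture) | OC(=O)CC/C=C(C)/CC/C=C(C)/CCC=C(C)c1ccccc1 | intermediate
10 | (4R,5R,8R,9R,10S)-4-phenyl-14,15,16,18-tetranorlabdan-13,8-olide (trans-decalin δ-lactone: 4α-Ph, 4β-Me, 5α-H, 10β-Me, 8β-Me, 8α-O, 9α-H) | O=C3O[C@]1(C)CC[C@@H]2[C@](C)(CCC[C@@]2(C)c4ccccc4)[C@H]1CC3 | intermediate
11 | (4R,5R,8R,9R,10S)-8,13-epoxy-4-phenyl-14,15,16,18-tetranorlabdan-13-ol (lactol, both C13 anomers) | OC3O[C@]1(C)CC[C@@H]2[C@](C)(CCC[C@@]2(C)c4ccccc4)[C@H]1CC3 | intermediate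
12 | (4R,5R,8R,9R,10S)-4-phenyl-15,16,18-trinorlabd-13-en-8-ol (8α-OH, 9β-but-3-enyl) | O[C@]1(C)CC[C@@H]2[C@](C)(CCC[C@@]2(C)c3ccccc3)[C@H]1CCC=C | intermediate
13 | (4R,5R,8R,9R,10S)-4-phenyl-15,16,18-trinorlabd-13-en-8-yl acetate | CC(=O)O[C@]1(C)CC[C@@H]2[C@](C)(CCC[C@@]2(C)c3ccccc3)[C@H]1CCC=C | intermediate
14 | (4R,5R,8R,9R,10S)-8-acetoxy-14,15,16-trinorlabdane-13,18-dioic acid, i.e. (1R,4aS,5R,6R,8aR)-6-acetoxy-5-(2-carboxyethyl)-1,4a,6-trimethyldecahydronaphthalene-1-carboxylic acid (CNP0196050.1) | CC(=O)O[C@]1(C)CC[C@@H]2[C@](C)(CCC[C@@]2(C)C(=O)O)[C@H]1CCC(=O)O | target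

**Step count**
Total: 9 steps. Longest linear sequence: 9 steps (1 → 14); 2 enters in step 1 and 7 in step 4.

**Three steps most likely to fail, with fallbacks**

Step 5 (asymmetric cascade). The benzylic ion pair may be too loose for high enantioselectivity. Protonation of the C4=C5 alkene of 9 would give a monocyclic δ-lactone. A minor axial-phenyl pathway would give the C4 epimer. The fallback gives up asymmetric catalysis and sets out from 9. Cyclisation with ClSO3H in 2-nitropropane at −78 °C gives the racemic lactone, that is 10 together with its mirror-image lactone F1. Preparative chromatography on a chiral stationary phase (supercritical CO2/MeOH) removes F1 and delivers 10, where the route resumes.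

Step 9 (double RuO4 unmasking). Phenyl degradation at the hindered quaternary C4 may lag behind alkene cleavage, or long exposure may oxidise C–H bonds of the acetate-bearing product. The fallback moves the arene degradation to the robust lactone and changes the end game to an ester-protected one. It sets out from 10 and comes back at 14. RuCl3/NaIO4 on 10 gives the lactone acid F2. KOH in aqueous MeOH at 60 °C opens the lactone to the dipotassium hydroxy dicarboxylate F3. BnBr in DMF alkylates both carboxylates to the dibenzyl ester F4, whose tertiary hydroxyl stays free. Ac2O, Et3N and 4-(dimethylamino)pyridine give the acetate F5. Hydrogenolysis (H2, Pd/C, EtOAc) then releases 14.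

Step 4 (Wittig with a hindered secondary ylide). Low conversion, or attack of the ylide on the ester, is possible. The fallback replaces olefination by addition and elimination. It sets out from 6 and comes back at 8. 1-Phenylethylmagnesium chloride in THF at −78 °C adds to the aldehyde only and gives the secondary alcohol F6. MsCl/Et3N converts it into the mesylate F7. DBU in toluene at 80 °C eliminates towards the acidic benzylic hydrogen to give the conjugated styrene 8, which is saponified to 9 as in step 4.

**Further compounds**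

F1 | step 5 | (4S,5S,8S,9S,10R)-4-phenyl-14,15,16,18-tetranorlabdan-13,8-olide (mirror image of 10) | O=C3O[C@@]1(C)CC[C@H]2[C@@](C)(CCC[C@]2(C)c4ccccc4)[C@@H]1CC3
F2 | step 9 | (4R,5R,8R,9R,10S)-13-oxo-8,13-epoxy-14,15,16-trinorlabdan-18-oic acid (lactone acid) | O=C3O[C@]1(C)CC[C@@H]2[C@](C)(CCC[C@@]2(C)C(=O)O)[C@H]1CC3
F3 | step 9 | dipotassium (4R,5R,8R,9R,10S)-8-hydroxy-14,15,16-trinorlabdane-13,18-dioate | [K+].[K+].O[C@]1(C)CC[C@@H]2[C@](C)(CCC[C@@]2(C)C(=O)[O-])[C@H]1CCC(=O)[O-]
F4 | step 9 | dibenzyl (4R,5R,8R,9R,10S)-8-hydroxy-14,15,16-trinorlabdane-13,18-dioate | O[C@]1(C)CC[C@@H]2[C@](C)(CCC[C@@]2(C)C(=O)OCc3ccccc3)[C@H]1CCC(=O)OCc4ccccc4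
F5 | step 9 | dibenzyl (4R,5R,8R,9R,10S)-8-acetoxy-14,15,16-trinorlabdane-13,18-dioate | CC(=O)O[C@]1(C)CC[C@@H]2[C@](C)(CCC[C@@]2(C)C(=O)OCc3ccccc3)[C@H]1CCC(=O)OCc4ccccc4
F6 | step 4 | ethyl (4E,8E)-12-hydroxy-5,9-dimethyl-13-phenyltetradeca-4,8-dienoate (diastereomer mixture) | CCOC(=O)CC/C=C(C)/CC/C=C(C)/CCC(O)C(C)c1ccccc1
F7 | step 4 | ethyl (4E,8E)-12-(methylsulfonyloxy)-5,9-dimethyl-13-phenyltetradeca-4,8-dienoate (diastereomer mixture) | CCOC(=O)CC/C=C(C)/CC/C=C(C)/CCC(OS(C)(=O)=O)C(C)c1ccccc1
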